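**Remarks on the chemistry**

- The target is read as a germacranolide and numbered accordingly: ring carbons C1–C10 (oxirane C1–C10, acetoxy groups on C3 and C9, olefin C4=C5, lactone oxygen on C6, side chain on C7), C11, C12 (lactone carbonyl), C13 (methyl on C11), C14 (methyl on C10), C15 (methyl on C4). Ring A is the ten-membered carbocycle, ring B the γ-lactone, ring C the oxirane.
- Assumption: aldehyde 1 is taken as a catalogue chemical, like 2 and 4.
- The CIP letter at C10 switches between R and S along the route only because the priority of C9 changes with its oxygen substituent; the geometry at C10 is never altered.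

## Analysis of the target

The target is (1S,3S,4E,6S,7S,9S,10R,11R)-3,9-diacetoxy-1,10-epoxygermacr-4-en-12,6-olide. Ring A carries an E-trisubstituted olefin (C4=C5) and a trans oxirane (ring C, C1–C10). Ring B (O–C6–C7–C11–C12) is fused trans across C6–C7. There are seven stereocentres: the oxirane is anti (erythro) to the C9 oxygen, H6 and H7 are trans, and the C13 methyl is cis to C8 (11αH), which is the less stable orientation on the lactone. C3 and C9 are remote from the C6/C7/C11 triad, so no direct relay links the two groups of centres. The 1,10-epoxide of a germacr-4-ene is opened transannularly by C4=C5 under acid, the 9-oxygen/epoxide pair can undergo epoxide migration under base, C11 can epimerise, and the acetates exclude hydride and strong base late in the route. The feature that invites the key move is the fusion bond C6–C7: in an open chain C6 is the carbonyl carbon of an enal (conjugated with C4=C5) and C7 is the β-carbon of the α-methyl enoate C7=C11–C12. Both are electrophilic, so a polarity-reversing one-electron reduction can join them; that one bond closes ring A, triggers ring B and creates C6, C7 and C11. The skeleton is also three α-methyl-α,β-unsaturated C5 units (C3–C4(C15)=C5–C6, C9–C10(C14)=C1–C2, C12–C11(C13)=C7–C8) joined at C2–C3 and C8–C9, both carbinol–methylene bonds of the vinylogous aldol type. The hard part is the closure of a strained ten-membered ring with control of three new centres relative to four resident ones.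

## Retrosynthetic reasoning

**19 ⇐ 18 ⇐ 17 (two O–acyl bonds, two O–Si bonds).** The acetates go on last. An allylic acetate at C3 would not survive the ester reduction of step 5 and, being γ to the C6 carbonyl, would be expelled in the electron-transfer step. C3 and C9 therefore travel as silyl ethers, and diol 18 is acetylated at the end.

**17 ⇐ 15 (C6–C7 and the lactone C12–O bond; key disconnection).** Cutting the fusion bond turns a bicyclic lactone with seven stereocentres into the open-chain enal–enoate 15 with four, all set by reagent control. The termini already have the right oxidation states, so no auxiliary functional group (halide, metal, sulfone) is needed, and the product is directly the 11,13-dihydro lactone. The forward reaction must generate a ketyl at C6, add it to C7 (ten-membered closure), protonate C11 and lactonise through hydroxy ester 16.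

**15 ⇐ 14 ⇐ 13 ⇐ 12 ⇐ 11 (ring C and functional-group changes).** The oxirane C–O bonds are cut back to the E-olefin C1=C10 of 11. In 11 the C9 hydroxyl is the only free allylic alcohol, so a Sharpless asymmetric epoxidation is both site-selective and reagent-controlled, and it is done on an open chain where no ring conformation interferes. Silylation at C9, removal of the benzylic ether at C6 and allylic oxidation then give 15.

**11 ⇐ 10 + 6 (C8–C9).** A catalytic enantioselective vinylogous Mukaiyama aldol addition of diene 6 to enal 10 makes the C9 carbinol, the E-enoate and all of C7, C8, C11, C12 and C13 in one step.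

**10 ⇐ 9 ⇐ 8 ⇐ 7 ⇐ 3 + 6 (C2–C3).** The same reaction with the same diene 6 and enal 3 gives 7 with the C3 carbinol. The ester of 7 is the future C9 and is adjusted to the aldehyde of 10 through 8 and 9.

**3 ⇐ 1 + 2 and 6 ⇐ 4.** Enal 3 comes from a Wittig reaction that fixes the E geometry of C4=C5. Diene 6 is the silyl dienolate of methyl tiglate 4, made through lithium dienolate 5.

## Alternatives that were turned down

**Alternative 1:** (textbook) C6–C7 by an intramolecular Nozaki–Hiyama–Kishi-type allylation. Aldehyde–allylic bromide A1 with CrCl2 would close ring A and, after lactonisation, give the α-methylene lactone A2; a conjugate reduction would then set C11. It was turned down because A1 needs an oxidised C13, which the tiglate unit does not provide, so the C7–C13 portion would have to be rebuilt by a separate acrylate addition and allylic bromination, several steps longer. A2 would also need a reduction that is selective for the exocyclic olefin and for one face in the presence of C4=C5 and the oxirane. The uncertainty about the facial sense of the closure relative to C3 and C9 is the same as in the chosen route, so more steps would buy no gain in control.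

**Alternative 2:** anionic oxy-Cope ring expansion, breaking C4–C9 and forming C6–C7. The 1,2-dialkenylcyclohexanol A3 (C9 carbinol carrying the E-alkenyl C8=C7–C11, C4 carrying methyl and an E-2-methoxyvinyl group) would rearrange through a chair to the cyclodecenone A4, with E-C4=C5 and C6/C7 relayed from the six-membered ring. It was turned down because the trans oxirane cannot be carried as an olefin in a cyclohexane; it must travel as a cis-diol acetonide and be closed late through a sulfonate. The carbinol carbon lies between two fully substituted carbons, so the alkenyl addition is severely hindered. The enol ether must be geometrically pure, the C6 oxygen arrives as a methyl ether, and the C9 ketone must later be reduced selectively inside ring A. The step count would be well above that of the chosen route.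

**Alternative 3:** ring-closing metathesis at C4=C5. Diene A5, with rings B and C and all seven stereocentres in place, would be treated with the second-generation Grubbs catalyst. It was turned down because a trisubstituted E-olefin in a ten-membered ring is strained and metathesis is expected to give the (4Z)-isomer A6 or cyclodimers. The 1,1-disubstituted olefin next to the C3 acetoxy group is also a slow partner, and the key step would create no stereocentre, so every centre of A5 would need its own step.

Key step: step 12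

## Route

Step 1
Reactants: 1 2-[(4-methoxyphenyl)methoxy]acetaldehyde; 2 2-(triphenyl-λ5-phosphanylidene)propanal
Product: 3 (2E)-4-[(4-methoxyphenyl)methoxy]-2-methylbut-2-enal
Conditions: toluene, 90 °C
Reagents that add atoms: none
Why: Wittig olefination with a stabilised formyl ylide should give the E-trisubstituted enal, which fixes the geometry of C4=C5 for the whole route.

Step 2
Reactants: 4 methyl (2E)-2-methylbut-2-enoate (methyl tiglate)
Product: 6 tert-butyl{[(1E)-1-methoxy-2-methylbuta-1,3-dien-1-yl]oxy}dimethylsilane, via lithium dienolate 5 (not isolated)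
Conditions: LDA (LiN(iPr)2), DMPU, THF, −78 °C; TBSCl, −78 °C → rt
Reagents that add atoms: tert-butyldimethylsilyl chloride, CC(C)(C)[Si](C)(C)Cl
Why: Kinetic γ-deprotonation of the enoate at its β-methyl group gives the extended enolate, which is silylated on oxygen; this one C5 diene later supplies both C9/C10/C14/C1/C2 and C12/C11/C13/C7/C8.

Step 3
Reactants: 3 (2E)-4-[(4-methoxyphenyl)methoxy]-2-methylbut-2-enal; 6 tert-butyl{[(1E)-1-methoxy-2-methylbuta-1,3-dien-1-yl]oxy}dimethylsilane
Product: 7 methyl (2E,5S,6E)-5-hydroxy-8-[(4-methoxyphenyl)methoxy]-2,6-dimethylocta-2,6-dienoate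
Conditions: SiCl4 (1.1 equiv), (S,S)-bis(phosphoramide) catalyst (two N,N'-dimethyl-1,1'-binaphthyl-2,2'-diamine phosphoramide units on an N,N'-dimethylpentane-1,5-diamine tether, 5 mol %), iPr2NEt (0.1 equiv), CH2Cl2, −78 °C; aq. NaHCO3
Reagents that add atoms: none
Why: Catalytic enantioselective vinylogous Mukaiyama aldol addition through a chiral phosphoramide-bound trichlorosilyl cation; the dienolate should react only at its γ-terminus and give the E-enoate. The (S,S)-catalyst is chosen for Si-face attack on the enal, which sets C3 as S; this sense is assigned by analogy with the Re-face preference of the (R,R)-catalyst with conjugated aldehydes.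

Step 4
Reactants: 7 methyl (2E,5S,6E)-5-hydroxy-8-[(4-methoxyphenyl)methoxy]-2,6-dimethylocta-2,6-dienoate
Product: 8 methyl (2E,5S,6E)-5-[(tert-butyldimethylsilyl)oxy]-8-[(4-methoxyphenyl)methoxy]-2,6-dimethylocta-2,6-dienoate
Conditions: TBSCl, imidazole, DMF, rt
Reagents that add atoms: tert-butyldimethylsilyl chloride, CC(C)(C)[Si](C)(C)Cl
Why: Standard silylation of the secondary allylic alcohol; a silyl ether is needed at C3 because an acetate would not survive step 5 and would be expelled in step 12.

Step 5
Reactants: 8 methyl (2E,5S,6E)-5-[(tert-butyldimethylsilyl)oxy]-8-[(4-methoxyphenyl)methoxy]-2,6-dimethylocta-2,6-dienoate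
Product: 9 (2E,5S,6E)-5-[(tert-butyldimethylsilyl)oxy]-8-[(4-methoxyphenyl)methoxy]-2,6-dimethylocta-2,6-dien-1-ol
Conditions: iBu2AlH (2.5 equiv), CH2Cl2, −78 °C; aq. Rochelle salt
Reagents that add atoms: none
Why: 1,2-Reduction of the α,β-unsaturated ester to the allylic alcohol; silyl and benzylic ethers are inert.

Step 6
Reactants: 9 (2E,5S,6E)-5-[(tert-butyldimethylsilyl)oxy]-8-[(4-methoxyphenyl)methoxy]-2,6-dimethylocta-2,6-dien-1-ol
Product: 10 (2E,5S,6E)-5-[(tert-butyldimethylsilyl)oxy]-8-[(4-methoxyphenyl)methoxy]-2,6-dimethylocta-2,6-dienal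
Conditions: MnO2, CH2Cl2, rt
Reagents that add atoms: none
Why: Neutral allylic oxidation should give the E-enal (the future C9 aldehyde) without touching the ethers or the olefin geometry.

Step 7
Reactants: 10 (2E,5S,6E)-5-[(tert-butyldimethylsilyl)oxy]-8-[(4-methoxyphenyl)methoxy]-2,6-dimethylocta-2,6-dienal; 6 tert-butyl{[(1E)-1-methoxy-2-methylbuta-1,3-dien-1-yl]oxy}dimethylsilane
Product: 11 methyl (2E,5S,6E,9S,10E)-9-[(tert-butyldimethylsilyl)oxy]-5-hydroxy-12-[(4-methoxyphenyl)methoxy]-2,6,10-trimethyldodeca-2,6,10-trienoate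
Conditions: SiCl4 (1.1 equiv), the (S,S)-bis(phosphoramide) catalyst of step 3 (5 mol %), iPr2NEt (0.1 equiv), CH2Cl2, −78 °C; aq. NaHCO3
Reagents that add atoms: none
Why: Second vinylogous Mukaiyama aldol addition with the same diene and catalyst; Si-face attack should set C9 as S under catalyst control, since C3 is five atoms away. The E-tiglate terminus C7=C11 formed here is the acceptor for step 12.

Step 8
Reactants: 11 methyl (2E,5S,6E,9S,10E)-9-[(tert-butyldimethylsilyl)oxy]-5-hydroxy-12-[(4-methoxyphenyl)methoxy]-2,6,10-trimethyldodeca-2,6,10-trienoate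
Product: 12 methyl (2E,5S)-5-[(2S,3S)-3-{(2S,3E)-2-[(tert-butyldimethylsilyl)oxy]-5-[(4-methoxyphenyl)methoxy]-3-methylpent-3-en-1-yl}-2-methyloxiran-2-yl]-5-hydroxy-2-methylpent-2-enoate
Conditions: Ti(OiPr)4 (0.3 equiv), L-(+)-diisopropyl tartrate (0.36 equiv), t-BuOOH, 4 Å sieves, CH2Cl2, −20 °C
Reagents that add atoms: tert-butyl hydroperoxide, CC(C)(C)OO
Why: Sharpless asymmetric epoxidation; only C1=C10 is allylic to a free hydroxyl, the enoate is electron-poor and C4=C5 has no free alcohol. With the L-(+)-tartrate the (9S)-alcohol is the fast-reacting, matched enantiomer and should give the anti (erythro) epoxy alcohol, which is the C1 and C10 geometry of the target.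

Step 9
Reactants: 12 methyl (2E,5S)-5-[(2S,3S)-3-{(2S,3E)-2-[(tert-butyldimethylsilyl)oxy]-5-[(4-methoxyphenyl)methoxy]-3-methylpent-3-en-1-yl}-2-methyloxiran-2-yl]-5-hydroxy-2-methylpent-2-enoate
Product: 13 methyl (2E,5S)-5-[(2R,3S)-3-{(2S,3E)-2-[(tert-butyldimethylsilyl)oxy]-5-[(4-methoxyphenyl)methoxy]-3-methylpent-3-en-1-yl}-2-methyloxiran-2-yl]-2-methyl-5-[(triethylsilyl)oxy]pent-2-enoate
Conditions: Et3SiCl, imidazole, DMAP (cat.), CH2Cl2, 0 °C → rt
Reagents that add atoms: chlorotriethylsilane, CC[Si](CC)(CC)Cl
Why: Silylation of the hindered C9 alcohol under non-acidic conditions; the triethylsilyl group is chosen because it can later be removed gently next to the oxirane.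

Step 10
Reactants: 13 methyl (2E,5S)-5-[(2R,3S)-3-{(2S,3E)-2-[(tert-butyldimethylsilyl)oxy]-5-[(4-methoxyphenyl)methoxy]-3-methylpent-3-en-1-yl}-2-methyloxiran-2-yl]-2-methyl-5-[(triethylsilyl)oxy]pent-2-enoate
Product: 14 methyl (2E,5S)-5-[(2R,3S)-3-{(2S,3E)-2-[(tert-butyldimethylsilyl)oxy]-5-hydroxy-3-methylpent-3-en-1-yl}-2-methyloxiran-2-yl]-2-methyl-5-[(triethylsilyl)oxy]pent-2-enoate
Conditions: DDQ, CH2Cl2/pH 7 buffer, 0 °C
Reagents that add atoms: none
Why: Oxidative cleavage of the 4-methoxybenzyl ether under buffered conditions should free the C6 alcohol; silyl ethers, oxirane and enoate are inert.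

Step 11
Reactants: 14 methyl (2E,5S)-5-[(2R,3S)-3-{(2S,3E)-2-[(tert-butyldimethylsilyl)oxy]-5-hydroxy-3-methylpent-3-en-1-yl}-2-methyloxiran-2-yl]-2-methyl-5-[(triethylsilyl)oxy]pent-2-enoate
Product: 15 methyl (2E,5S)-5-[(2R,3S)-3-{(2S,3E)-2-[(tert-butyldimethylsilyl)oxy]-3-methyl-5-oxopent-3-en-1-yl}-2-methyloxiran-2-yl]-2-methyl-5-[(triethylsilyl)oxy]pent-2-enoate
Conditions: MnO2, CH2Cl2, rt
Reagents that add atoms: none
Why: Neutral allylic oxidation should give the E-enal at C6 and complete the enal–enoate precursor of the key step.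

Step 12
Reactants: 15 methyl (2E,5S)-5-[(2R,3S)-3-{(2S,3E)-2-[(tert-butyldimethylsilyl)oxy]-3-methyl-5-oxopent-3-en-1-yl}-2-methyloxiran-2-yl]-2-methyl-5-[(triethylsilyl)oxy]pent-2-enoate
Product: 17 (1S,3S,4E,6S,7S,9S,10R,11R)-3-[(tert-butyldimethylsilyl)oxy]-1,10-epoxy-9-[(triethylsilyl)oxy]germacr-4-en-12,6-olide, via hydroxy ester 16 (not isolated)
Conditions: SmI2 (3 equiv), t-BuOH (3 equiv), THF, −78 → −20 °C, 15 added over 8 h (final 0.002 M); pH 7 buffer
Reagents that add atoms: none
Why: Proposed new method: SmI2 reduces the enal of 15 to a samarium-bound ketyl whose C6 adds to C7, the β-carbon of the E-enoate, within a chelate between the ketyl oxygen and the ester carbonyl; a second equivalent reduces the resulting C11 radical to the samarium enolate, tert-butanol protonates it, and alkoxide 16 closes the lactone with loss of methoxide. The closest known reaction type is the SmI2-mediated ketyl–olefin coupling of aldehydes with α,β-unsaturated esters to γ-lactones, including intramolecular cases that close eight-membered carbocycles; a ten-membered closure from an enal-derived ketyl has not been shown. Ring A closes by a 10-exo-trig addition of the ketyl to the enoate, made feasible by the two rigid E-type units (C4=C5 and the trans oxirane) that leave few rotors and fold the chain; ring B closes by 5-exo-trig acyl substitution. C6 and C7 are set together in the chelated transition state, where the ketyl C–O bond and the E-enoate are aligned so that H6 and H7 end up anti (trans-lactone); their sense relative to C3, C9 and the oxirane is expected to follow the fold that keeps both silyloxy groups pseudo-equatorial. C11 is set by protonation of the chelated samarium enolate from the face of H7, away from C8, which is the 11R orientation. The step needs C6–C7 coupling to outrun pinacol dimerisation, coupling through C4 and two-electron reduction with loss of the C3 silyloxy group; high dilution with slow addition, the absence of HMPA, the poor silyloxide leaving group, the fully substituted C4 and the chelate that holds C6 next to C7 are meant to secure this.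

Step 13
Reactants: 17 (1S,3S,4E,6S,7S,9S,10R,11R)-3-[(tert-butyldimethylsilyl)oxy]-1,10-epoxy-9-[(triethylsilyl)oxy]germacr-4-en-12,6-olide
Product: 18 (1S,3S,4E,6S,7S,9S,10S,11R)-1,10-epoxy-3,9-dihydroxygermacr-4-en-12,6-olide
Conditions: Bu4NF, AcOH (1:1), THF, 0 °C → rt
Reagents that add atoms: none
Why: Buffered fluoride should remove both silyl ethers near neutrality; this avoids acid, which would trigger transannular opening of the oxirane by C4=C5, and free base, which could cause epoxide migration or C11 epimerisation.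

Step 14
Reactants: 18 (1S,3S,4E,6S,7S,9S,10S,11R)-1,10-epoxy-3,9-dihydroxygermacr-4-en-12,6-olide
Product: 19 (1S,3S,4E,6S,7S,9S,10R,11R)-3,9-diacetoxy-1,10-epoxygermacr-4-en-12,6-olide (target)
Conditions: Ac2O, pyridine, DMAP (cat.), CH2Cl2, 0 °C → rt
Reagents that add atoms: acetic anhydride, CC(=O)OC(C)=O
Why: DMAP-catalysed acetylation of both secondary alcohols, including the hindered C9 hydroxyl; the mild base should leave C11 and the oxirane untouched.

## Compound list

1 | 2-[(4-methoxyphenyl)methoxy]acetaldehyde | O=CCOCc1ccc(OC)cc1 | starting material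
2 | 2-(triphenyl-λ5-phosphanylidene)propanal | CC(C=O)=P(c1ccccc1)(c1ccccc1)c1ccccc1 | starting material
3 | (2E)-4-[(4-methoxyphenyl)methoxy]-2-methylbut-2-enal | O=C/C(C)=C/COCc1ccc(OC)cc1 | intermediate
4 | methyl (2E)-2-methylbut-2-enoate (methyl tiglate) | COC(=O)/C(C)=C/C | starting material
5 | lithium dienolate of methyl tiglate (methoxy group cis to the vinyl group) | [Li+].CO/C([O-])=C(/C)C=C | intermediate (not isolated)
6 | tert-butyl{[(1E)-1-methoxy-2-methylbuta-1,3-dien-1-yl]oxy}dimethylsilane | CO/C(O[Si](C)(C)C(C)(C)C)=C(/C)C=C | intermediate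
7 | methyl (2E,5S,6E)-5-hydroxy-8-[(4-methoxyphenyl)methoxy]-2,6-dimethylocta-2,6-dienoate | COC(=O)/C(C)=C/C[C@H](O)/C(C)=C/COCc1ccc(OC)cc1 | intermediate
8 | methyl (2E,5S,6E)-5-[(tert-butyldimethylsilyl)oxy]-8-[(4-methoxyphenyl)methoxy]-2,6-dimethylocta-2,6-dienoate | COC(=O)/C(C)=C/C[C@H](O[Si](C)(C)C(C)(C)C)/C(C)=C/COCc1ccc(OC)cc1 | intermediate
9 | (2E,5S,6E)-5-[(tert-butyldimethylsilyl)oxy]-8-[(4-methoxyphenyl)methoxy]-2,6-dimethylocta-2,6-dien-1-ol | OC/C(C)=C/C[C@H](O[Si](C)(C)C(C)(C)C)/C(C)=C/COCc1ccc(OC)cc1 | intermediate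
10 | (2E,5S,6E)-5-[(tert-butyldimethylsilyl)oxy]-8-[(4-methoxyphenyl)methoxy]-2,6-dimethylocta-2,6-dienal | O=C/C(C)=C/C[C@H](O[Si](C)(C)C(C)(C)C)/C(C)=C/COCc1ccc(OC)cc1 | intermediate
11 | methyl (2E,5S,6E,9S,10E)-9-[(tert-butyldimethylsilyl)oxy]-5-hydroxy-12-[(4-methoxyphenyl)methoxy]-2,6,10-trimethyldodeca-2,6,10-trienoate | COC(=O)/C(C)=C/C[C@H](O)/C(C)=C/C[C@H](O[Si](C)(C)C(C)(C)C)/C(C)=C/COCc1ccc(OC)cc1 | intermediate
12 | methyl (2E,5S)-5-[(2S,3S)-3-{(2S,3E)-2-[(tert-butyldimethylsilyl)oxy]-5-[(4-methoxyphenyl)methoxy]-3-methylpent-3-en-1-yl}-2-methyloxiran-2-yl]-5-hydroxy-2-methylpent-2-enoate | COC(=O)/C(C)=C/C[C@H](O)[C@]1(C)O[C@H]1C[C@H](O[Si](C)(C)C(C)(C)C)/C(C)=C/COCc1ccc(OC)cc1 | intermediate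
13 | methyl (2E,5S)-5-[(2R,3S)-3-{(2S,3E)-2-[(tert-butyldimethylsilyl)oxy]-5-[(4-methoxyphenyl)methoxy]-3-methylpent-3-en-1-yl}-2-methyloxiran-2-yl]-2-methyl-5-[(triethylsilyl)oxy]pent-2-enoate | COC(=O)/C(C)=C/C[C@H](O[Si](CC)(CC)CC)[C@]1(C)O[C@H]1C[C@H](O[Si](C)(C)C(C)(C)C)/C(C)=C/COCc1ccc(OC)cc1 | intermediate
14 | methyl (2E,5S)-5-[(2R,3S)-3-{(2S,3E)-2-[(tert-butyldimethylsilyl)oxy]-5-hydroxy-3-methylpent-3-en-1-yl}-2-methyloxiran-2-yl]-2-methyl-5-[(triethylsilyl)oxy]pent-2-enoate | COC(=O)/C(C)=C/C[C@H](O[Si](CC)(CC)CC)[C@]1(C)O[C@H]1C[C@H](O[Si](C)(C)C(C)(C)C)/C(C)=C/CO | intermediate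
15 | methyl (2E,5S)-5-[(2R,3S)-3-{(2S,3E)-2-[(tert-butyldimethylsilyl)oxy]-3-methyl-5-oxopent-3-en-1-yl}-2-methyloxiran-2-yl]-2-methyl-5-[(triethylsilyl)oxy]pent-2-enoate | COC(=O)/C(C)=C/C[C@H](O[Si](CC)(CC)CC)[C@]1(C)O[C@H]1C[C@H](O[Si](C)(C)C(C)(C)C)/C(C)=C/C=O | intermediate
16 | methyl (1S,3S,4E,6S,7S,9S,10R,11R)-3-[(tert-butyldimethylsilyl)oxy]-1,10-epoxy-6-hydroxy-9-[(triethylsilyl)oxy]germacr-4-en-12-oate (present as its samarium alkoxide) | CC(C)(C)[Si](C)(C)O[C@H]1C[C@@H]2O[C@@]2(C)[C@@H](O[Si](CC)(CC)CC)C[C@@H]([C@@H](C)C(=O)OC)[C@H](O)/C=C/1C | intermediate (not isolated)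
17 | (1S,3S,4E,6S,7S,9S,10R,11R)-3-[(tert-butyldimethylsilyl)oxy]-1,10-epoxy-9-[(triethylsilyl)oxy]germacr-4-en-12,6-olide | CC(C)(C)[Si](C)(C)O[C@H]1C[C@@H]2O[C@@]2(C)[C@@H](O[Si](CC)(CC)CC)C[C@@H]2[C@@H](/C=C/1C)OC(=O)[C@@H]2C | intermediate
18 | (1S,3S,4E,6S,7S,9S,10S,11R)-1,10-epoxy-3,9-dihydroxygermacr-4-en-12,6-olide | O[C@H]1C[C@@H]2O[C@@]2(C)[C@@H](O)C[C@@H]2[C@@H](/C=C/1C)OC(=O)[C@@H]2C | intermediate
19 | (1S,3S,4E,6S,7S,9S,10R,11R)-3,9-diacetoxy-1,10-epoxygermacr-4-en-12,6-olide | CC(=O)O[C@H]1C[C@@H]2O[C@@]2(C)[C@@H](OC(C)=O)C[C@@H]2[C@@H](/C=C/1C)OC(=O)[C@@H]2C | target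

## Step count and least certain steps

Total step count: 14. Longest linear sequence: 13 steps (steps 1 and 3–14; step 2 prepares diene 6, which is used twice).

**Step 12 (key step, carries the label "Proposed new method:").** The ten-membered closure is slow, so the ketyl may be consumed first by bimolecular pinacol coupling, by bond formation through C4, or by a second electron transfer followed by loss of the C3 silyloxy group. The facial sense of the closure relative to C3, C9 and the oxirane rests on a conformational argument, and protonation at C11 may be unselective. Trivalent samarium salts formed in the flask could also open the oxirane if the mixture is allowed to warm. Fallback with known chemistry, a ring contraction in place of the ring closure, from 14 back to 17: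
- Chlorination of the C6 alcohol of 14 (MsCl, 2,4,6-collidine, LiCl, DMF, 0 °C) gives the allylic chloride F1.
- iBu2AlH (CH2Cl2, −78 °C) reduces the ester to the chloro alcohol F2.
- NaH in THF at high dilution closes the thirteen-membered diallylic ether F3 by Williamson etherification.
- n-BuLi (THF, −78 °C) deprotonates C6 and the [2,3]-Wittig rearrangement contracts the ring to the ten-membered homoallylic alcohol F4, with the C6–C7 bond, the 6-hydroxyl and an isopropenyl group on C7; this type of ring contraction is precedented for 6,7-trans germacranolide frameworks.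
- Hydroboration of the 1,1-disubstituted olefin with 9-BBN and oxidation with NaBO3 gives the diol F5, whose C11 configuration would have to be checked at that stage.
- Oxidative lactonisation (TEMPO, PhI(OAc)2) returns 17.

**Step 7 (step 3 carries the same risk on a simpler substrate).** The facial sense or level of induction of the catalyst with an α-methyl-β-alkyl enal may be lower than with aryl-conjugated aldehydes, and some attack at the α-carbon of the dienolate may compete. Fallback from 10 back to 11: an uncatalysed Mukaiyama vinylogous aldol addition of 6 to 10 (BF3·OEt2, CH2Cl2, −78 °C) gives the C9 epimer mixture F6. Oxidation (Dess–Martin periodinane, NaHCO3) gives the dienone F7, used without delay because its C8 methylene is doubly activated. Corey–Bakshi–Shibata reduction with the (R)-methyl oxazaborolidine and catecholborane, with the alkenyl group as the large substituent, returns 11 with (9S) configuration.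

**Step 8.** The secondary allylic alcohol with a 2-methyl-substituted olefin turns over slowly on titanium, so incomplete conversion and titanium-promoted opening of the product epoxy alcohol are the likely failures. Fallback from 9 back to 12, with the oxirane made before the C8–C9 bond: Sharpless epoxidation of the primary allylic alcohol 9 (Ti(OiPr)4, L-(+)-diethyl tartrate, t-BuOOH, −20 °C), a fast and reliable substrate class, gives the epoxy alcohol F8. Oxidation (Dess–Martin periodinane, NaHCO3) gives the epoxy aldehyde F9. Addition of diene 6 (BF3·OEt2, −78 °C) with attack anti to the oxirane C–O bond (Felkin–Anh control) should give the anti epoxy alcohol 12.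

**Step 13.** Removal of the hindered C9 silyl ether may need long exposure to fluoride, during which transannular opening of the oxirane by C4=C5 or epoxide migration to C9–C10 may set in. Fallback from 12 back to 19, in which C9 carries its final acetate from the start and only the unhindered allylic silyl ether at C3 has to be removed: acetylation of 12 (Ac2O, pyridine, DMAP) gives acetate F10. The conditions of steps 10, 11 and 12 then give alcohol F11, enal F12 and lactone F13 in turn. Brief buffered desilylation (Bu4NF, AcOH) gives the 3-hydroxy 9-acetate F14, and acetylation as in step 14 returns 19.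

## Further compounds

F1 | step 12 | C6 allylic chloride corresponding to 14 | COC(=O)/C(C)=C/C[C@H](O[Si](CC)(CC)CC)[C@]1(C)O[C@H]1C[C@H](O[Si](C)(C)C(C)(C)C)/C(C)=C/CCl
F2 | step 12 | chloro alcohol (C12 primary allylic alcohol, C6 chloride) | OC/C(C)=C/C[C@H](O[Si](CC)(CC)CC)[C@]1(C)O[C@H]1C[C@H](O[Si](C)(C)C(C)(C)C)/C(C)=C/CCl
F3 | step 12 | thirteen-membered diallylic ether (O bridging C6 and C12) | O1C/C(C)=C/C[C@H](O[Si](CC)(CC)CC)[C@]2(C)O[C@H]2C[C@H](O[Si](C)(C)C(C)(C)C)/C(C)=C/C1
F4 | step 12 | ten-membered 6-hydroxy-7-isopropenyl carbocycle (ring-contracted homoallylic alcohol) | CC(C)(C)[Si](C)(C)O[C@H]1C[C@@H]2O[C@@]2(C)[C@@H](O[Si](CC)(CC)CC)C[C@@H](C(C)=C)[C@H](O)/C=C/1C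
F5 | step 12 | 6,12-diol with (11R)-methyl | CC(C)(C)[Si](C)(C)O[C@H]1C[C@@H]2O[C@@]2(C)[C@@H](O[Si](CC)(CC)CC)C[C@@H]([C@@H](C)CO)[C@H](O)/C=C/1C
F6 | step 7 | C9 epimer mixture of 11 | COC(=O)/C(C)=C/CC(O)/C(C)=C/C[C@H](O[Si](C)(C)C(C)(C)C)/C(C)=C/COCc1ccc(OC)cc1
F7 | step 7 | C9 ketone (dienone) corresponding to 11 | COC(=O)/C(C)=C/CC(=O)/C(C)=C/C[C@H](O[Si](C)(C)C(C)(C)C)/C(C)=C/COCc1ccc(OC)cc1
F8 | step 8 | [(2S,3S)-3-{(2S,3E)-2-[(tert-butyldimethylsilyl)oxy]-5-[(4-methoxyphenyl)methoxy]-3-methylpent-3-en-1-yl}-2-methyloxiran-2-yl]methanol | OC[C@]1(C)O[C@H]1C[C@H](O[Si](C)(C)C(C)(C)C)/C(C)=C/COCc1ccc(OC)cc1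
F9 | step 8 | (2R,3S)-3-{(2S,3E)-2-[(tert-butyldimethylsilyl)oxy]-5-[(4-methoxyphenyl)methoxy]-3-methylpent-3-en-1-yl}-2-methyloxirane-2-carbaldehyde | O=C[C@]1(C)O[C@H]1C[C@H](O[Si](C)(C)C(C)(C)C)/C(C)=C/COCc1ccc(OC)cc1
F10 | step 13 | C9 acetate of 12 | COC(=O)/C(C)=C/C[C@H](OC(C)=O)[C@]1(C)O[C@H]1C[C@H](O[Si](C)(C)C(C)(C)C)/C(C)=C/COCc1ccc(OC)cc1
F11 | step 13 | C9 acetate, C6 alcohol | COC(=O)/C(C)=C/C[C@H](OC(C)=O)[C@]1(C)O[C@H]1C[C@H](O[Si](C)(C)C(C)(C)C)/C(C)=C/CO
F12 | step 13 | C9 acetate, C6 enal | COC(=O)/C(C)=C/C[C@H](OC(C)=O)[C@]1(C)O[C@H]1C[C@H](O[Si](C)(C)C(C)(C)C)/C(C)=C/C=O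
F13 | step 13 | 9-acetoxy-3-[(tert-butyldimethylsilyl)oxy]-1,10-epoxygermacr-4-en-12,6-olide | CC(C)(C)[Si](C)(C)O[C@H]1C[C@@H]2O[C@@]2(C)[C@@H](OC(C)=O)C[C@@H]2[C@@H](/C=C/1C)OC(=O)[C@@H]2C
F14 | step 13 | 9-acetoxy-1,10-epoxy-3-hydroxygermacr-4-en-12,6-olide | O[C@H]1C[C@@H]2O[C@@]2(C)[C@@H](OC(C)=O)C[C@@H]2[C@@H](/C=C/1C)OC(=O)[C@@H]2C
A1 | alternative 1 | enal with a (2Z)-2-(bromomethyl)enoate terminus (allylation precursor) | COC(=O)/C(CBr)=C/C[C@H](O[Si](CC)(CC)CC)[C@]1(C)O[C@H]1C[C@H](O[Si](C)(C)C(C)(C)C)/C(C)=C/C=O
A2 | alternative 1 | 11(13)-methylene lactone of the bis-silyl germacranolide | CC(C)(C)[Si](C)(C)O[C@H]1C[C@@H]2O[C@@]2(C)[C@@H](O[Si](CC)(CC)CC)C[C@@H]2[C@@H](/C=C/1C)OC(=O)C2=C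
A3 | alternative 2 | 1,2-dialkenylcyclohexanol (C9 carbinol, C4 methyl and E-2-methoxyvinyl, C1/C10 cis-diol acetonide, C3 silyl ether) | O[C@@]1(/C=C/[C@@H](C)CO[Si](C)(C)C(C)(C)C)[C@]2(C)OC(C)(C)O[C@@H]2C[C@H](O[Si](C)(C)C(C)(C)C)[C@@]1(C)/C=C/OC
A4 | alternative 2 | ten-membered C9 ketone from the oxy-Cope rearrangement (6-methoxy, E-C4=C5) | CC(C)(C)[Si](C)(C)O[C@H]1C[C@H]2OC(C)(C)O[C@@]2(C)C(=O)C[C@@H]([C@@H](C)CO[Si](C)(C)C(C)(C)C)[C@H](OC)/C=C/1C
A5 | alternative 3 | seco-diene lactone (vinyl on C6, isopropenyl on C3) | C=C(C)[C@@H](OC(C)=O)C[C@@H]1O[C@@]1(C)[C@@H](OC(C)=O)C[C@@H]1[C@@H](C=C)OC(=O)[C@@H]1C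
A6 | alternative 3 | (4Z)-isomer of the target | CC(=O)O[C@H]1C[C@@H]2O[C@@]2(C)[C@@H](OC(C)=O)C[C@@H]2[C@@H](/C=C\1C)OC(=O)[C@@H]2C
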